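The easy mistake with the grey run is to take its last reading for the top of a hot flask, so I follow the speed at which target appears and how that speed dies away.

the same everywhere: starting material 0.010 M

|  | first nucleophile | second nucleophile | temperature | remark | time |
|---|---|---|---|---|---|
| grey | 9 mM | 0.017 M | 100 °C | run made earlier |  |
| north-east | 9.00 mM | 0.0110 M | 100 °C |  | 2.5 d |
| north | 9.00 mM | 0.0110 M | 75 °C |  | 2.5 d |
| north-west | 9.00 mM | 0.0110 M | 50 °C |  | 2.5 d |

grey run (percent of the starting material charged)

| time / h | target / % |
|---|---|
| 1.50 | 10.5 |
| 4.00 | 22.7 |
| 8.00 | 26.8 |
| 12.0 | 28.8 |

(readings scatter by 1 percentage point)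

- the flask that comes out highest in amount of target, in percent of the starting material charged, or "all alike" when all lie within 1.5 percentage points (north-east / north / north-west / all alike)
- target at the end, in percent of the starting material charged, north-east
- target at the end, in percent of the starting material charged, north
- target at the end, in percent of the starting material charged, north-west

- the earlier runs do not show what temperature does; that part of a forecast is a guess

In the grey run, target appears at 0.0700 /h of the charge up to the first reading, then at 0.0488 /h, 0.0103 /h and 0.00500 /h. Each step slows it by a factor of 1.43, 4.74 and 2.06. These are rough, given a scatter of 1 percentage point per reading. I take the slowing to follow the fraction of starting material left, a first-order fall. From the first interval to the last, the speed drops by a factor of 14.0 over 9.25 h between midpoints, so it falls at 0.285 /h. The time in which the speed halves, my half-time, is 2.43 h.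

By that fall I reckon the speed at the last grey reading at 0.002826 /h, and dividing by the fall gives 0.99 points still to come, so I read the top of the grey run, with the scatter of its readings, near 29.8%. North-east has 24.7 halvings in its time, so I put it at that same top. One run cannot show what its lower second nucleophile does. For the cooler flasks I have no number of my own, since the earlier runs do not show what temperature does.

The forecast gives 33% for north-east, 30% for north and 13% for north-west, with north-east highest, calling the hot flask “well past the plateau”. Its north-east figure is higher than mine.

    starting material → intermediate (k = 7.04 × 10⁻⁵ /s, Ea = 105 kJ/mol)
    first nucleophile + intermediate → target (k = 1.47 /M/s, Ea = 72.0 kJ/mol)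
    second nucleophile + intermediate → other capture product (k = 0.0418 /M/s, Ea = 74.0 kJ/mol)
    intermediate → solvolysis product (k = 0.0206 /s, Ea = 90.0 kJ/mol)
    starting material + intermediate → side product (k = 3.30 × 10⁻⁴ /M/s, Ea = 88.0 kJ/mol)
    target ⇌ isomer of the product (K = 0.739, k = 2.31 × 10⁻⁶ /s, Ea = 119 kJ/mol, ΔH = 6.00 kJ/mol)
    (constants at 100 °C)

The flask north comes out highest at 31.3%, against 24.0% in north-east and 4.58% in north-west, and north-east lies below both my reading of the top and the forecast. North-east held 27.7% of target at 1.25 d and 24.0% at 2.50 d, while its isomer of the product went from 5.70% to 9.48%. My half-time gives 0.0192% of starting material in north-east at 1.25 d, and the flask holds 0.0499%. In north, 26.2% of starting material left at 2.50 d means 1.93 halvings, so its half-time averages 31.1 h, against the 2.43 h I read off the grey run.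

Readings and results stem from a simulated flask on assumed constants; scatter was added.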